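I have no constants for this flask, so I start from the charges and the two earlier runs.

all flasks: starting material 0.050 M; free catalyst 15 mol%
- Friday's: second substrate 2 equiv; reagent 0.80 equiv; impurity 0.18 mM; run made earlier
- Sunday's: second substrate 2 equiv; reagent 0.80 equiv; impurity 14 mM; run made earlier
- zeta: second substrate 2.00 equiv; reagent 0.800 equiv; impurity 0.15 mM; time 3.0 min
- alpha: second substrate 2.00 equiv; reagent 0.800 equiv; impurity 0.40 mM; time 3.0 min
- theta: second substrate 2.00 equiv; reagent 0.800 equiv; impurity 1.2 mM; time 3.0 min
- eta: second substrate 2.00 equiv; reagent 0.800 equiv; impurity 4.0 mM; time 3.0 min
- beta: second substrate 2.00 equiv; reagent 0.800 equiv; impurity 12 mM; time 3.0 min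

- Friday's (time / s: target / %, starting material / %): 10.0: 3.7, 92.4; 12.0: 7.2, 89.0; 15.0: 6.8, 88.9; 25.0: 12.4, 80.9; 40.0: 16.9, 75.1; 60.0: 25.1, 72.0; 90.0: 29.8, 62.1
- Sunday's (time / s: target / %, starting material / %): 10.0: 0.5, 97.6; 12.0: 0.6, 96.8; 15.0: 2.0, 100.9; 25.0: 1.3, 99.6; 40.0: 2.1, 99.4; 60.0: 0.2, 98.7; 90.0: 0.5, 99.8

(readings scatter by 1 percentage point)

- the earlier runs were read with a standard deviation of 1 percentage point
- steps thought possible: starting material + free catalyst <-> catalyst intermediate A; reagent + catalyst intermediate A -> free catalyst + target; second substrate + free catalyst <-> catalyst intermediate B; reagent + catalyst intermediate B -> free catalyst + second product; free catalyst + impurity -> spent catalyst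
- "hardly changes" means that all values lie within two and a half points (for a concentration: within two and a half percent of the largest)

* amount of target at the end, in percent of the starting material charged for zeta, alpha, theta, eta, beta, in this order
* the shape of the row from first to last (hardly changes / falls, then rises / rises all the way / falls all the way / rises, then falls)

I keep a ledger of the reagent. At 0.800 equiv it is less than the second substrate at 2.00 equiv and less than the one equivalent of starting material, so it is the limiting reagent. The first entry is target, made when reagent meets catalyst intermediate A. The second is second product, made when reagent meets catalyst intermediate B. The steps on the list give the impurity no entry, because it takes free catalyst and leaves reagent alone. So the books close when target and second product together reach 0.800 equiv, provided some catalyst outlasts the impurity; if none does, they stay open.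

The catalyst charge is 7.50 mM. Sunday's run had 14 mM of impurity, more than that charge, and its target reading at 40.0 s is 2.1%, with a scatter of 1 percentage point. I therefore take the loss as immediate and one for one. In eta, 4.0 mM of impurity leaves 46.7% of the catalyst. I call the fraction of the charge that outlasts the impurity the live share. Friday's run has a live share of 97.6%.

My reckoning is that each flask runs along Friday's curve on a slower clock. The 3.0 min of eta then count as 86.1 s of Friday's time, which is less than 90.0 s. So I expect eta just under Friday's reading of 29.8% at that time. In beta, 12 mM exceeds the charge, so I expect about what Sunday's run gave. The live share falls along the row, so I expect the row to fall.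

The forecast reads 41%, 40%, 38.5%, 29% and 1%, a row that falls all the way. Its ground is: “Scaling k with surviving catalyst, with the plateau unchanged”. Its eta value lies just below the Friday reading I took.

The flasks give 47.0%, 46.4%, 44.2%, 32.7% and 1.60%, a row that falls all the way.

    starting material + free catalyst ⇌ catalyst intermediate A (K = 30.0 L mol⁻¹, k = 5.50 L mol⁻¹ s⁻¹)
    reagent + catalyst intermediate A → free catalyst + target (k = 2.30 L mol⁻¹ s⁻¹)
    second substrate + free catalyst ⇌ catalyst intermediate B (K = 3.80 L mol⁻¹, k = 2.80 L mol⁻¹ s⁻¹)
    reagent + catalyst intermediate B → free catalyst + second product (k = 1.50 L mol⁻¹ s⁻¹)
    free catalyst + impurity → spent catalyst (k = 110 L mol⁻¹ s⁻¹)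

At 3.00 min, eta holds 53.3% of the catalyst charge as spent catalyst and still has 48.4% of its reagent, so its ledger stands open. Free catalyst and both intermediates there add up to 46.7% of the catalyst charge, against a live share of 46.7%. The same one-for-one subtraction, turned round for beta, leaves 37.5% of the impurity charged, and at 3.00 min beta holds 37.5% of its impurity.

Readings and results are simulated with constants of no real substance; noise was put on by code.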